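Amounts at the end of the runs open a dispute about the flask.

| flask | solid substrate | protic impurity | remark | time |
|---|---|---|---|---|
| delta | 0.56 M | 0.83 M | run made earlier |  |
| zeta | 1.2 M | 0.83 M | run made earlier |  |
| beta | 0.83 M | 1.2 M | run made earlier |  |
| flask | 0.83 M | 0.830 M |  | 25 min |

| run | time / min | product / % | solid substrate / % |
|---|---|---|---|
| delta | 6.00 | 2 | 71 |
| delta | 8.00 | 2 | 61 |
| delta | 10.0 | 4 | 50 |
| delta | 12.0 | 5 | 45 |
| delta | 15.0 | 8 | 29 |
| delta | 20.0 | 14 | 7 |
| delta | 25.0 | 16 | 2 |
| zeta | 6.00 | 2 | 87 |
| zeta | 8.00 | 5 | 83 |
| zeta | 10.0 | 4 | 76 |
| zeta | 12.0 | 4 | 71 |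
| zeta | 15.0 | 7 | 69 |
| zeta | 20.0 | 5 | 58 |
| zeta | 25.0 | 7 | 47 |
| beta | 6.00 | 1 | 79 |
| beta | 8.00 | 6 | 75 |
| beta | 12.0 | 4 | 58 |
| beta | 20.0 | 5 | 35 |
| beta | 25.0 | 8 | 17 |

(scatter of a reading: 1.5 percentage points)

- solid substrate is a solid; its amount is given per volume of the solution
- at the start none of the solid substrate is in solution

1. when, up to 25 min, the flask holds most product
2. the amount of product, in percent of the solid substrate charged, at that time

One chemist points to zeta and beta, where product ends at 7 % and 8 % of the charge, and expects the flask to stay flat near these levels. The other sees a competition: what dissolves becomes product or is lost to protic impurity, and the impurity is used up on the way. This side's forecast is 13 % at 25 min, on the ground that “it should keep rising to 25 min”.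

My own reckoning rests on the crossing level H×, a selectivity written as a concentration: the impurity concentration H at which product and loss take equal shares of what dissolves, so that product's share is H×/(H×+H). At delta's last reading 0.459 M had been lost. Counting one impurity per loss, impurity averaged 0.600 M, and the ratio of product to loss then gives H× = 0.117 M.

The flask opens above this level, with a share of 12.4 %. Solid left delta at 0.0260 M/min, so about 0.651 M of the flask's 0.83 M dissolves by 25 min. The opening share then gives 9.70 %, which is below the forecast; I hold it as a lower limit, since the share grows as impurity falls.

The simulation gives 11.6 % at 25.0 min, more than the flat view expected and within the forecast's margin.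

    starting material → intermediate (k = 0.0129 /s)
    intermediate → product (k = 0.00920 /s)
    starting material + protic impurity → quenched substrate (k = 0.121 /M/s)
    solid substrate ⇌ starting material, rate k4*(cs4 - [starting material]) while solid is left; crystals form when [starting material] > cs4 (solubility = 42.0 mM, k = 0.0117 /s)

The flat view has the flask's opening, with 0.390 % of product at 2.50 min. At 12.2 min in the flask, starting material has a half-life of 0.17 min against quenching and 0.90 min against forming intermediate, a factor of 5.23. At 25.0 min the flask still holds 0.305 M of impurity, above H×, with quenched substrate at 63.3 % against product at 11.6 %.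

In the neighbour flask, with 0.21 M of protic impurity, the opening share is 35.8 %; 58.7 % of the charge has left the solid by 25.0 min, so the lower limit there is 21.0 %. The computed best there is 30.1 %.

Readings and results stem from a simulated flask with constants of no real substance, noise included.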